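## Retrosynthetic overview

1. Euchrenone b1 (6) ⇒ 6,8,3'-triallylgenistein (4). The disconnection is a triple olefin cross-metathesis (3 × allyl → prenyl), run last under neutral conditions so the acid-sensitive o-prenylphenols never meet acid.
2. 4 ⇒ genistein tri-O-allyl ether (3) by a triple aromatic Claisen rearrangement. All three aryl–C bonds form in one operation, and the regiochemistry converges because C6 and C8 are the only free A-ring sites and 3'/5' are equivalent.
3. 3 ⇒ genistein (1) + allyl bromide (2) by exhaustive O-allylation.
4. Ring order: no ring is formed. Rings A, C and B are bought intact in genistein.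

**Assumption 1:** The target (C30H34O5) has no stereocentre and no E/Z-isomeric olefin, so it is achiral. "Single enantiomer" therefore needs no stereocontrol.

**Assumption 2:** Genistein is taken as a catalogue starting material available in multigram quantities.

## Route

**Step 1**
Reactants: 1 genistein (5,7,4'-trihydroxyisoflavone); 2 allyl bromide
Product: 3 5,7-bis(allyloxy)-3-[4-(allyloxy)phenyl]-4H-chromen-4-one (C24H22O5)
Conditions: allyl bromide (6 equiv), K2CO3 (6 equiv), cat. KI, dry DMF, 60 °C, 16 h
Reagents that add atoms: allyl bromide, C=CCBr
Why: This is a threefold Williamson O-alkylation in which the acidic 7- and 4'-OH react first, excess electrophile and base in warm DMF overcome the chelated 5-OH, anhydrous carbonate leaves the pyranone closed, and no stereocentre is formed.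

**Step 2**
Reactants: 3 genistein tri-O-allyl ether
Product: 4 6,8-diallyl-3-(3-allyl-4-hydroxyphenyl)-5,7-dihydroxy-4H-chromen-4-one (6,8,3'-triallylgenistein, C24H22O5, an isomer of 3)
Conditions: degassed PhNEt2, 210 °C (sealed tube or μW), Ar, 3–6 h; then EtOAc / cold 1 M HCl wash to remove the amine
Reagents that add atoms: none
Why: Three thermal [3,3] aromatic Claisen rearrangements occur (4'-O→C3', 7-O→C8, 5-O→C6), and if the 7-O-allyl goes to C6 instead, the 5-O-allyl reaches C8 by Claisen–Cope (para-Claisen), so every pathway gives the same 6,8,3'-triallyl triphenol with no stereocentre created.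

**Step 3**
Reactants: 4 6,8,3'-triallylgenistein; 5 2-methyl-2-butene
Product: 6 euchrenone b1 (5,7-dihydroxy-3-[4-hydroxy-3-(3-methylbut-2-enyl)phenyl]-6,8-bis(3-methylbut-2-enyl)-4H-chromen-4-one, C30H34O5)
Conditions: Grubbs II (2 × 4 mol %), 2-methyl-2-butene/CH2Cl2 1:1 (large excess), 40 °C, sealed tube, 16–24 h; chromatography on neutral silica
Reagents that add atoms: 2-methyl-2-butene, CC=C(C)C (delivers =C(CH3)2 to each allyl; the terminal CH2 leaves as propene)
Why: In this triple olefin cross-metathesis the terminal allyl arenes react, any crotyl or homodimer by-products re-enter the cycle, the trisubstituted prenyl olefins accumulate as an unreactive sink, and the neutral conditions spare the free phenols and the chromone C2=C3 and prevent chroman formation (prenyl has no E/Z issue).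

## Compound list

| No. | Name | SMILES | Role |
|---|---|---|---|
| 1 | Genistein | O=c1c(-c2ccc(O)cc2)coc2cc(O)cc(O)c12 | starting material |
| 2 | Allyl bromide | C=CCBr | starting material |
| 3 | 5,7,4'-Tri-O-allylgenistein | C=CCOc1ccc(-c2coc3cc(OCC=C)cc(OCC=C)c3c2=O)cc1 | intermediate |
| 4 | 6,8,3'-Triallylgenistein | C=CCc1cc(-c2coc3c(CC=C)c(O)c(CC=C)c(O)c3c2=O)ccc1O | intermediate |
| 5 | 2-Methyl-2-butene | CC=C(C)C | starting material |
| 6 | Euchrenone b1 (achiral) | CC(C)=CCc1cc(-c2coc3c(CC=C(C)C)c(O)c(CC=C(C)C)c(O)c3c2=O)ccc1O | target |

**Total step count:** 3
**Longest linear sequence:** 3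

## Steps most likely to fail, with fallbacks

1. **Step 2, triple Claisen.**
   - Risks: incomplete migration of the slower 4'-ether, thermal loss of the 5-O-allyl group, and cyclisation of o-allylphenols to dihydrobenzofurans.
   - Fallback: drop the sigmatropic approach and assemble the skeleton convergently with the prenyl groups already in place.
     - C,C-diprenylate 2,4,6-trihydroxyacetophenone (prenyl bromide, aq. KOH), then bis-MOM protect.
     - Form the enaminone with DMF-DMA and cyclise with I2 to the 3-iodochromone.
     - Couple by Suzuki–Miyaura with 4-(MOMO)-3-prenylphenylboronic acid pinacol ester, then remove the MOM groups with mild acid.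

2. **Step 3, triple cross-metathesis on a free triphenol.**
   - Risks: catalyst sequestration by the chelating phenol/carbonyl, allyl→propenyl isomerisation, and hard-to-separate partially converted or crotyl products.
   - Fallback: replace metathesis with cleavage and olefination.
     - Protect 4 as TBS ethers.
     - Cleave the three allyl groups by Lemieux–Johnson oxidation (OsO4/NaIO4) to the tris(arylacetaldehyde).
     - Carry out a triple Wittig reaction with Ph3P=C(CH3)2, then desilylate with TBAF, so no acid is used.

3. **Step 1, exhaustive O-allylation.**
   - Risks: the hydrogen-bonded 5-OH remains free, or competing C-allylation occurs.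
   - Fallback: avoid the 5-ether with an iterative sequence.
     - Make only the 7,4'-di-O-allyl ether (K2CO3, acetone) and rearrange it to 8,3'-diallylgenistein.
     - Re-allylate the 7-OH and run a second Claisen, which can only go to C6, to reach the same compound 4.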